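**Retrosynthetic overview**
1. Ring C is formed last: target 9 comes from acid-mediated O1–C2 closure and loss of methanol from the o-hydroxyaryl β-keto acetal 7. Rings A and B are bought.
2. 7 comes from its benzyl ether 6, which comes from chalcone 5 by a Tl(III)-mediated oxidative 1,2-aryl shift that moves ring B from Cβ to Cα (the future C3).
3. 5 comes from a Claisen–Schmidt aldol condensation of acetophenone 2 with 2,3,4-trimethoxybenzaldehyde 3. This is the key C–C bond and becomes C2–C3 of the isoflavone.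
4. 2 comes from O-benzylation of commercial 2'-hydroxy-4',5'-dimethoxyacetophenone 1.

Assumption: the target is an achiral, planar isoflavone with no stereocentre, so "single enantiomer" needs no stereocontrol; the stereocentres in 4, 6, 7 and 8 are racemic and disappear on aromatisation.

**Step 1**
Reactants: 1 1-(2-hydroxy-4,5-dimethoxyphenyl)ethanone
Product: 2 1-[2-(benzyloxy)-4,5-dimethoxyphenyl]ethanone
Conditions: BnBr (1.2 equiv), K2CO3 (2 equiv), DMF, 60 °C, 6 h
Reagents that add atoms: benzyl bromide BrCc1ccccc1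
Why: Williamson ether synthesis on the chelated phenol in a polar aprotic solvent; the benzyl ether masks the p-methoxyphenol, which Tl(III) would otherwise oxidise, and blocks flavanone or aurone formation later.

**Step 2**
Reactants: 2 1-[2-(benzyloxy)-4,5-dimethoxyphenyl]ethanone; 3 2,3,4-trimethoxybenzaldehyde
Product: 5 (E)-1-[2-(benzyloxy)-4,5-dimethoxyphenyl]-3-(2,3,4-trimethoxyphenyl)prop-2-en-1-one, via β-hydroxy ketone aldol adduct 4 (not isolated)
Conditions: 50% aq. KOH (3 equiv), EtOH, rt, 24–48 h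
Reagents that add atoms: none
Why: Claisen–Schmidt (crossed aldol) condensation in which only the methyl ketone can enolise and the aldehyde cannot, followed by E1cB dehydration to the conjugated E-enone under thermodynamic control.

**Step 3**
Reactants: 5 (E)-1-[2-(benzyloxy)-4,5-dimethoxyphenyl]-3-(2,3,4-trimethoxyphenyl)prop-2-en-1-one
Product: 6 rac-1-[2-(benzyloxy)-4,5-dimethoxyphenyl]-3,3-dimethoxy-2-(2,3,4-trimethoxyphenyl)propan-1-one
Conditions: Tl(NO3)3·3H2O (1.1 equiv), MeOH/HC(OMe)3 (3:1), rt, 2–4 h; filter off TlNO3, aq. NaHCO3 wash, chromatography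
Reagents that add atoms: methanol CO
Why: Thallium(III) nitrate oxidative rearrangement of a chalcone: oxythallation of the enone, 1,2-shift of the electron-rich 2,3,4-trimethoxyphenyl group from Cβ to Cα with loss of Tl(I), and capture of the oxocarbenium ion by methanol; the new stereocentre is racemic and is removed in step 5.

**Step 4**
Reactants: 6 rac-1-[2-(benzyloxy)-4,5-dimethoxyphenyl]-3,3-dimethoxy-2-(2,3,4-trimethoxyphenyl)propan-1-one
Product: 7 rac-1-(2-hydroxy-4,5-dimethoxyphenyl)-3,3-dimethoxy-2-(2,3,4-trimethoxyphenyl)propan-1-one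
Conditions: H2 (1 atm), 10% Pd/C, EtOAc, rt, monitored by TLC
Reagents that add atoms: none
Why: Catalytic hydrogenolysis of the benzyl aryl ether under neutral conditions, which leaves the aryl ketone, the dimethyl acetal and the aryl methyl ethers untouched at 1 atm and room temperature.

**Step 5**
Reactants: 7 rac-1-(2-hydroxy-4,5-dimethoxyphenyl)-3,3-dimethoxy-2-(2,3,4-trimethoxyphenyl)propan-1-one
Product: 9 6,7,2',3',4'-pentamethoxyisoflavone, via 2-methoxyisoflavanone 8 (not isolated)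
Conditions: conc. HCl/MeOH (1:9), reflux, 2 h
Reagents that add atoms: none
Why: Acid-catalysed transacetalisation by the ortho phenol closes the six-membered ring, and elimination of methanol is driven by formation of the aromatic γ-pyrone (the classical isoflavone ring closure); no stereocentre remains.

**Compound list**
1 | 1-(2-hydroxy-4,5-dimethoxyphenyl)ethanone | CC(=O)c1cc(OC)c(OC)cc1O | starting material
2 | 1-[2-(benzyloxy)-4,5-dimethoxyphenyl]ethanone | CC(=O)c1cc(OC)c(OC)cc1OCc1ccccc1 | intermediate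
3 | 2,3,4-trimethoxybenzaldehyde | COc1ccc(C=O)c(OC)c1OC | starting material
4 | rac-1-[2-(benzyloxy)-4,5-dimethoxyphenyl]-3-hydroxy-3-(2,3,4-trimethoxyphenyl)propan-1-one (aldol adduct, not isolated) | COc1ccc(C(O)CC(=O)c2cc(OC)c(OC)cc2OCc2ccccc2)c(OC)c1OC | intermediate
5 | (E)-1-[2-(benzyloxy)-4,5-dimethoxyphenyl]-3-(2,3,4-trimethoxyphenyl)prop-2-en-1-one | COc1ccc(/C=C/C(=O)c2cc(OC)c(OC)cc2OCc2ccccc2)c(OC)c1OC | intermediate
6 | rac-1-[2-(benzyloxy)-4,5-dimethoxyphenyl]-3,3-dimethoxy-2-(2,3,4-trimethoxyphenyl)propan-1-one | COC(OC)C(C(=O)c1cc(OC)c(OC)cc1OCc1ccccc1)c1ccc(OC)c(OC)c1OC | intermediate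
7 | rac-1-(2-hydroxy-4,5-dimethoxyphenyl)-3,3-dimethoxy-2-(2,3,4-trimethoxyphenyl)propan-1-one | COC(OC)C(C(=O)c1cc(OC)c(OC)cc1O)c1ccc(OC)c(OC)c1OC | intermediate
8 | 2,6,7-trimethoxy-3-(2,3,4-trimethoxyphenyl)chroman-4-one (racemic diastereomer mixture, not isolated) | COC1Oc2cc(OC)c(OC)cc2C(=O)C1c1ccc(OC)c(OC)c1OC | intermediate
9 | 6,7,2',3',4'-pentamethoxyisoflavone (achiral) | COc1cc2occ(-c3ccc(OC)c(OC)c3OC)c(=O)c2cc1OC | target

**Total step count:** 5
**Longest linear sequence:** 5 steps (1 → 2 → 5 → 6 → 7 → 9)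

**Three steps most likely to fail, with fallbacks**

Step 3 (oxidative rearrangement) is the riskiest: Tl(III) may over-oxidise the electron-rich rings or cause a second rearrangement to an ester. The fallback sets out from 5 and comes back at 9. Weitz–Scheffer epoxidation of 5 (30% H2O2, aq. NaOH, MeOH/THF, 0 °C to rt) gives the racemic trans-epoxy ketone [2-(benzyloxy)-4,5-dimethoxyphenyl][(2R*,3S*)-3-(2,3,4-trimethoxyphenyl)oxiran-2-yl]methanone F1. BF3·OEt2 in CH2Cl2 at 0 °C opens it at the benzylic carbon and triggers a 1,2-aroyl shift to the α-formyl deoxybenzoin 3-[2-(benzyloxy)-4,5-dimethoxyphenyl]-3-oxo-2-(2,3,4-trimethoxyphenyl)propanal F2. Hydrogenolysis (H2, Pd/C, EtOAc) frees the phenol, which closes at once onto the aldehyde to give 2-hydroxy-6,7-dimethoxy-3-(2,3,4-trimethoxyphenyl)chroman-4-one F3. Catalytic TsOH in warm toluene dehydrates F3 to 9.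

Step 4 (hydrogenolysis) can fail through poisoning of the palladium by thallium residues or through over-reduction of the aryl ketone. The fallback sets out from 1 and comes back at 7, replacing benzyl by an acid-labile MOM group so that no hydrogenation is needed. Treatment of 1 with NaH and MOMCl in DMF at 0 °C gives 1-[4,5-dimethoxy-2-(methoxymethoxy)phenyl]ethanone F4. Claisen–Schmidt condensation of F4 with 3 (KOH, EtOH, rt) gives (E)-1-[4,5-dimethoxy-2-(methoxymethoxy)phenyl]-3-(2,3,4-trimethoxyphenyl)prop-2-en-1-one F5. Tl(NO3)3·3H2O in MeOH/HC(OMe)3 converts F5 into rac-1-[4,5-dimethoxy-2-(methoxymethoxy)phenyl]-3,3-dimethoxy-2-(2,3,4-trimethoxyphenyl)propan-1-one F6. HCl in MeOH removes the MOM group from F6 to give 7, which in the same refluxing acid goes on to 9 as in step 5.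

Step 2 (Claisen–Schmidt condensation) can stall with the hindered ortho-benzyloxy ketone and the electron-rich ortho-substituted aldehyde, or lose material to Cannizzaro and Michael side reactions. The fallback sets out from 2 and comes back at 5, forming the enone by a Wittig olefination. CuBr2 (2 equiv) in refluxing EtOAc/CHCl3 brominates 2 at the methyl group to give 1-[2-(benzyloxy)-4,5-dimethoxyphenyl]-2-bromoethanone F7. PPh3 in toluene converts F7 into {2-[2-(benzyloxy)-4,5-dimethoxyphenyl]-2-oxoethyl}triphenylphosphonium bromide F8. Aqueous NaOH/CH2Cl2 deprotonates F8 to the stabilised ylide 1-[2-(benzyloxy)-4,5-dimethoxyphenyl]-2-(triphenyl-λ5-phosphanylidene)ethanone F9. Heating F9 with 3 in refluxing toluene gives the E-chalcone 5.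

**Further compounds**
F1 | step 3 | [2-(benzyloxy)-4,5-dimethoxyphenyl][(2R*,3S*)-3-(2,3,4-trimethoxyphenyl)oxiran-2-yl]methanone (racemic trans-epoxide) | O=C(c1cc(OC)c(OC)cc1OCc1ccccc1)[C@@H]1O[C@H]1c1ccc(OC)c(OC)c1OC
F2 | step 3 | rac-3-[2-(benzyloxy)-4,5-dimethoxyphenyl]-3-oxo-2-(2,3,4-trimethoxyphenyl)propanal | O=CC(C(=O)c1cc(OC)c(OC)cc1OCc1ccccc1)c1ccc(OC)c(OC)c1OC
F3 | step 3 | 2-hydroxy-6,7-dimethoxy-3-(2,3,4-trimethoxyphenyl)chroman-4-one (racemic diastereomer mixture) | OC1Oc2cc(OC)c(OC)cc2C(=O)C1c1ccc(OC)c(OC)c1OC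
F4 | step 4 | 1-[4,5-dimethoxy-2-(methoxymethoxy)phenyl]ethanone | CC(=O)c1cc(OC)c(OC)cc1OCOC
F5 | step 4 | (E)-1-[4,5-dimethoxy-2-(methoxymethoxy)phenyl]-3-(2,3,4-trimethoxyphenyl)prop-2-en-1-one | COCOc1cc(OC)c(OC)cc1C(=O)/C=C/c1ccc(OC)c(OC)c1OC
F6 | step 4 | rac-1-[4,5-dimethoxy-2-(methoxymethoxy)phenyl]-3,3-dimethoxy-2-(2,3,4-trimethoxyphenyl)propan-1-one | COCOc1cc(OC)c(OC)cc1C(=O)C(C(OC)OC)c1ccc(OC)c(OC)c1OC
F7 | step 2 | 1-[2-(benzyloxy)-4,5-dimethoxyphenyl]-2-bromoethanone | BrCC(=O)c1cc(OC)c(OC)cc1OCc1ccccc1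
F8 | step 2 | {2-[2-(benzyloxy)-4,5-dimethoxyphenyl]-2-oxoethyl}triphenylphosphonium bromide | [Br-].O=C(C[P+](c1ccccc1)(c1ccccc1)c1ccccc1)c1cc(OC)c(OC)cc1OCc1ccccc1
F9 | step 2 | 1-[2-(benzyloxy)-4,5-dimethoxyphenyl]-2-(triphenyl-λ5-phosphanylidene)ethanone | O=C(C=P(c1ccccc1)(c1ccccc1)c1ccccc1)c1cc(OC)c(OC)cc1OCc1ccccc1
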